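**Plan**

- Numbering used throughout (1-benzoxepine): O1, C2 (=CHBr), C3 and C4 (oxirane), C5, C5a, C6 (CMe2), C7 (CHBr), C8, C9, C9a (C–CH3). The enabling feature is that O1–C2(=CHBr)–C3(CH3)–C4 of the oxepane ring is, once the oxirane is read as a C3=C4 alkene, a 2-alkoxy-1,3-diene. Such a diene is what an alkenyl–alkene Heck coupling gives when a C3 alkenyl iodide attacks the oxygen-bearing carbon of a 2-bromovinyl ether.
- Retrosynthetic cuts, in order: the two oxirane C–O bonds (back to C3=C4); C2–C3 (Heck closure of the oxepine ring); O1–C2 (O-bromovinylation of the C9a alcohol); C3=C4 (Wittig on a lactol); then C7–Br, C5a–C6 and C9a–O (bromonium polyene cyclisation).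
- Forward order: ring A arises first, together with a temporary γ-lactone ring that holds the C9a oxygen and C4 at aldehyde level. The lactone is reduced and opened by olefination, the oxygen is armed, the oxepine ring is closed, and the oxirane ring comes last.
- Stereochemistry: C7, C5a and C9a come from the catalyst-controlled bromonium cyclisation (chair, E-alkene, trans fusion, equatorial bromine). The E-bromomethylidene group comes from syn-insertion/syn-elimination on a Z-bromovinyl ether. C3 and C4 come from substrate-controlled epoxidation anti to the C9a methyl group.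

Key step: step 5

Assumption: (3E)-homogeranic acid is bought as such, and the enantiomer of the Lewis base catalyst in step 1 is the one that puts bromine on the face of C7=C8 that leads to the (5S) lactone; this sense has to be assigned on the first run.

**Route**

Step 1
Reactants: 1 (3E)-4,8-dimethylnona-3,7-dienoic acid (homogeranic acid)
Product: 2 (3aS,5S,7aS)-5-bromo-4,4,7a-trimethylhexahydro-1-benzofuran-2(3H)-one (trans-fused bromolactone)
Conditions: N-bromosuccinimide (1.1 equiv), chiral BINOL-derived thiophosphoramide Lewis base (10 mol %), toluene/CH2Cl2, −78 °C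
Reagents that add atoms: N-bromosuccinimide, O=C1CCC(=O)N1Br
Why: Catalytic enantioselective bromonium-induced polyene cyclisation ended by lactonisation: the chiral Lewis base–Br+ complex should brominate one face of the distal, more electron-rich C7=C8 alkene (sets C5 of 2), and anti addition across the E-C3=C4 alkene through a chair transition state closed by the carboxyl oxygen sets C3a and C7a (trans fusion, equatorial bromine).

Step 2
Reactants: 2 (3aS,5S,7aS)-5-bromo-4,4,7a-trimethylhexahydro-1-benzofuran-2(3H)-one
Product: 3 (3aS,5S,7aS)-5-bromo-4,4,7a-trimethyloctahydro-1-benzofuran-2-ol (lactol, mixture of anomers)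
Conditions: i-Bu2AlH (1.1 equiv), CH2Cl2, −78 °C; then aq. potassium sodium tartrate
Reagents that add atoms: none
Why: Partial reduction of a lactone to the lactol, which should stop at the aldehyde level because the tetrahedral aluminium alkoxide is stable at −78 °C; the hindered equatorial secondary bromide should not react, and the new anomeric centre is of no consequence.

Step 3
Reactants: 3 (3aS,5S,7aS)-5-bromo-4,4,7a-trimethyloctahydro-1-benzofuran-2-ol
Product: 5 (1S,2S,4S)-4-bromo-2-[(2Z)-3-iodobut-2-en-1-yl]-1,3,3-trimethylcyclohexan-1-ol, via hydroxy aldehyde 4 (not isolated)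
Conditions: EtPPh3I, n-BuLi, THF, rt; I2, −78 °C; NaN(SiMe3)2, −20 °C; then 3, −78 → 0 °C
Reagents that add atoms: ethyltriphenylphosphonium iodide, CC[P+](c1ccccc1)(c1ccccc1)c1ccccc1.[I-]; iodine, II
Why: Stork–Zhao-type Wittig olefination: the base opens the strained trans-fused lactol to the aldehyde 4, and the non-stabilised α-iodo ylide should give the Z-2-iodoalkene (iodine cis to the chain) through the kinetic cis-oxaphosphetane; no sp3 stereocentre is touched.

Step 4
Reactants: 5 (1S,2S,4S)-4-bromo-2-[(2Z)-3-iodobut-2-en-1-yl]-1,3,3-trimethylcyclohexan-1-ol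
Product: 7 (1S,2S,4S)-4-bromo-1-{[(Z)-2-bromoethenyl]oxy}-2-[(2Z)-3-iodobut-2-en-1-yl]-1,3,3-trimethylcyclohexane, via potassium alkoxide 6 (not isolated)
Conditions: KH (2.2 equiv), THF, 0 °C; then 1,2-dibromoethene (1.5 equiv), 0 °C → rt
Reagents that add atoms: 1,2-dibromoethene, BrC=CBr
Why: Nucleophilic addition of an alkoxide to a haloalkyne made in the flask (the reaction type that gives 1,2-dichlorovinyl ethers from trichloroethene): the base eliminates HBr from dibromoethene, and the tertiary alkoxide should add anti to the resulting bromoethyne at its CH carbon, which gives the Z-2-bromovinyl ether (oxygen cis to bromine).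

Step 5
Reactants: 7 (1S,2S,4S)-4-bromo-1-{[(Z)-2-bromoethenyl]oxy}-2-[(2Z)-3-iodobut-2-en-1-yl]-1,3,3-trimethylcyclohexane
Product: 8 (2E,5aS,7S,9aS)-7-bromo-2-(bromomethylidene)-3,6,6,9a-tetramethyl-2,5,5a,6,7,8,9,9a-octahydro-1-benzoxepine
Conditions: Pd(OAc)2 (10 mol %), PPh3 (20 mol %), Ag2CO3 (1.5 equiv), MeCN, 40 °C, dark
Reagents that add atoms: none
Why: Proposed new method: zerovalent palladium inserts into the alkenyl C–I bond of 7 (far faster than into the donor-substituted alkenyl C–Br or the alkyl C–Br bond), Ag2CO3 removes iodide, the cationic alkenylpalladium adds syn across the enol ether C=C with the alkenyl carbon C3 going to the oxygen-bearing carbon C2 and palladium to the CHBr carbon, and after rotation about the exocyclic bond syn-β-hydride elimination of the only β-hydrogen (on C2) releases 8. The closest known reaction type is the intramolecular Mizoroki–Heck alkenylation of vinyl ethers at the oxygen-bearing carbon; what is new is a bromine on the other alkene carbon, carried through an α-bromoalkylpalladium intermediate that has no β-leaving group and so should only lose hydride. The oxepine ring closes in the 7-exo-trig mode. No sp3 stereocentre is formed; the E geometry of the bromomethylidene group is fixed by the Z geometry of the bromovinyl ether, because syn insertion followed by syn elimination places the new C2–C3 bond cis to bromine. The step needs site-selective oxidative addition (secured by the iodide and the mild temperature), bond formation at C2 and not at the CHBr carbon (secured by the exo tether, which would otherwise demand an eight-membered ring, and by the polarisation of the enol ether), and no re-addition of palladium hydride to the diene (secured by the silver base).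

Step 6
Reactants: 8 (2E,5aS,7S,9aS)-7-bromo-2-(bromomethylidene)-3,6,6,9a-tetramethyl-2,5,5a,6,7,8,9,9a-octahydro-1-benzoxepine
Product: 9 (2E,3R,4R,5aS,7S,9aS)-7-bromo-2-(bromomethylidene)-3,4-epoxy-3,6,6,9a-tetramethyldecahydro-1-benzoxepine (target CNP0375295.1)
Conditions: dimethyldioxirane (1.05 equiv), acetone/CH2Cl2, −40 → 0 °C
Reagents that add atoms: dimethyldioxirane, CC1(C)OO1
Why: Electrophilic epoxidation by a dioxirane under neutral conditions: the trisubstituted C3=C4 alkene should react before the C2 enol ether alkene, which its bromine deactivates, and the oxidant should approach the face of the seven-membered ring anti to the axial C9a methyl group, which sets C3 and C4 together as the cis-fused oxirane.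

**Compound list**

1 | (3E)-4,8-dimethylnona-3,7-dienoic acid (homogeranic acid) | CC(C)=CCC/C(C)=C/CC(=O)O | starting material
2 | (3aS,5S,7aS)-5-bromo-4,4,7a-trimethylhexahydro-1-benzofuran-2(3H)-one | CC1(C)[C@@H](Br)CC[C@]2(C)OC(=O)C[C@@H]12 | intermediate
3 | (3aS,5S,7aS)-5-bromo-4,4,7a-trimethyloctahydro-1-benzofuran-2-ol (anomer mixture) | CC1(C)[C@@H](Br)CC[C@]2(C)OC(O)C[C@@H]12 | intermediate
4 | [(1S,3S,6S)-3-bromo-6-hydroxy-2,2,6-trimethylcyclohexyl]acetaldehyde (not isolated) | CC1(C)[C@@H](Br)CC[C@](C)(O)[C@H]1CC=O | intermediate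
5 | (1S,2S,4S)-4-bromo-2-[(2Z)-3-iodobut-2-en-1-yl]-1,3,3-trimethylcyclohexan-1-ol | CC1(C)[C@@H](Br)CC[C@](C)(O)[C@H]1C/C=C(/C)I | intermediate
6 | potassium (1S,2S,4S)-4-bromo-2-[(2Z)-3-iodobut-2-en-1-yl]-1,3,3-trimethylcyclohexan-1-olate (not isolated) | CC1(C)[C@@H](Br)CC[C@](C)([O-])[C@H]1C/C=C(/C)I.[K+] | intermediate
7 | (1S,2S,4S)-4-bromo-1-{[(Z)-2-bromoethenyl]oxy}-2-[(2Z)-3-iodobut-2-en-1-yl]-1,3,3-trimethylcyclohexane | CC1(C)[C@@H](Br)CC[C@](C)(O/C=C\Br)[C@H]1C/C=C(/C)I | intermediate
8 | (2E,5aS,7S,9aS)-7-bromo-2-(bromomethylidene)-3,6,6,9a-tetramethyl-2,5,5a,6,7,8,9,9a-octahydro-1-benzoxepine | CC1(C)[C@@H](Br)CC[C@]2(C)O/C(=C/Br)C(C)=CC[C@@H]12 | intermediate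
9 | (2E,3R,4R,5aS,7S,9aS)-7-bromo-2-(bromomethylidene)-3,4-epoxy-3,6,6,9a-tetramethyldecahydro-1-benzoxepine (CNP0375295.1) | CC1(C)[C@@H](Br)CC[C@]2(C)O/C(=C/Br)[C@]3(C)O[C@@H]3C[C@@H]12 | target

**Step count and risks**

Total step count: 6. Longest linear sequence: 6 steps (1 → 9).

Steps most likely to fail:

1. Step 5 (the step that carries the label). Zerovalent palladium may also insert into the alkenyl C–Br bond of the bromovinyl ether in 7 or in 8, or the α-bromoalkylpalladium intermediate may lose bromide before β-hydride elimination; either process would give debrominated dienes and oligomers. The fallback uses known reactions only, sets out from 7 and comes back at 8. LiN(i-Pr)2 (2.2 equiv) in THF at −78 °C removes HBr by anti elimination to give the terminal alkynyl ether (1S,2S,4S)-4-bromo-1-(ethynyloxy)-2-[(2Z)-3-iodobut-2-en-1-yl]-1,3,3-trimethylcyclohexane F1, which must be kept below 40 °C. Pd(PPh3)4 with Me3SnSnMe3 in THF at 40 °C should then bring about oxidative addition, 7-exo-dig syn-carbopalladation of the alkyne and stannylation, giving (2E,5aS,7S,9aS)-7-bromo-3,6,6,9a-tetramethyl-2-[(trimethylstannyl)methylidene]-2,5,5a,6,7,8,9,9a-octahydro-1-benzoxepine F2 with tin cis to C3. N-Bromosuccinimide in CH2Cl2 at −78 °C should replace tin by bromine with retention and give 8.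

2. Step 1. Uncatalysed background bromination, and bromolactonisation at the C3=C4 alkene next to the acid, may erode enantioselectivity and site selectivity. The fallback sets out from 1 and comes back at 2, and replaces asymmetric catalysis by resolution. 2,4,4,6-Tetrabromocyclohexa-2,5-dien-1-one in MeNO2 should give the racemic trans-fused bromolactone F3. AlMe3 with (S)-1-phenylethylamine opens it to two diastereomeric hydroxy amides, N-[(1S)-1-phenylethyl]-2-[(1S,3S,6S)-3-bromo-6-hydroxy-2,2,6-trimethylcyclohexyl]acetamide F4 and its (1R,3R,6R) diastereomer F5, which are separated by chromatography or crystallisation. F4 is relactonised with TsOH in toluene at 80 °C to 2, with release of the amine.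

3. Step 6. The oxidant may deliver oxygen to the face syn to the C9a methyl group. The fallback sets out from 8 and comes back at 9, and delivers the oxygen to the face opposite to the one that an electrophile attacks. N-Bromosuccinimide in THF/H2O at 0 °C should add bromine to C4 on the face preferred by electrophiles, and water opens at the tertiary allylic C3 from the other face. This gives the bromohydrin (2E,3S,4S,5aS,7S,9aS)-4,7-dibromo-2-(bromomethylidene)-3,6,6,9a-tetramethyldecahydro-1-benzoxepin-3-ol F6. K2CO3 in MeOH then closes the oxirane with inversion at C4 to give 9.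

**Further compounds**

F1 | step 5 | (1S,2S,4S)-4-bromo-1-(ethynyloxy)-2-[(2Z)-3-iodobut-2-en-1-yl]-1,3,3-trimethylcyclohexane | CC1(C)[C@@H](Br)CC[C@](C)(OC#C)[C@H]1C/C=C(/C)I
F2 | step 5 | (2E,5aS,7S,9aS)-7-bromo-3,6,6,9a-tetramethyl-2-[(trimethylstannyl)methylidene]-2,5,5a,6,7,8,9,9a-octahydro-1-benzoxepine | CC1(C)[C@@H](Br)CC[C@]2(C)O/C(=C/[Sn](C)(C)C)C(C)=CC[C@@H]12
F3 | step 1 | racemic (3aS*,5S*,7aS*)-5-bromo-4,4,7a-trimethylhexahydro-1-benzofuran-2(3H)-one | CC1(C)[C@@H](Br)CC[C@]2(C)OC(=O)C[C@@H]12.CC1(C)[C@H](Br)CC[C@@]2(C)OC(=O)C[C@H]12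
F4 | step 1 | N-[(1S)-1-phenylethyl]-2-[(1S,3S,6S)-3-bromo-6-hydroxy-2,2,6-trimethylcyclohexyl]acetamide | CC1(C)[C@@H](Br)CC[C@](C)(O)[C@H]1CC(=O)N[C@@H](C)c1ccccc1
F5 | step 1 | N-[(1S)-1-phenylethyl]-2-[(1R,3R,6R)-3-bromo-6-hydroxy-2,2,6-trimethylcyclohexyl]acetamide | CC1(C)[C@H](Br)CC[C@@](C)(O)[C@@H]1CC(=O)N[C@@H](C)c1ccccc1
F6 | step 6 | (2E,3S,4S,5aS,7S,9aS)-4,7-dibromo-2-(bromomethylidene)-3,6,6,9a-tetramethyldecahydro-1-benzoxepin-3-ol | CC1(C)[C@@H](Br)CC[C@]2(C)O/C(=C/Br)[C@](C)(O)[C@@H](Br)C[C@@H]12
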